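**Assumption:** the target (2'-O-methylstenosporic acid) has no stereocentre and is achiral, so there is no enantiomer to select. Olivetolic acid and 5-propylresorcinol are taken as purchasable.

## Retrosynthetic overview

1. Final step is CHO → CO2H on depside aldehyde 11, so the ring B acid never needs a protecting group.
2. The depside ester C(=O)–O bond is disconnected to ring A acid 3 and ring B phenol 9 (TFAA esterification).
3. Acid 3 comes from olivetolic acid 1 by ester/4-O-methylation, then saponification.
4. Phenol 9 comes from 5-propylresorcinol 4 by Vilsmeier formylation, then 4-O-MOM, 2-O-Me, MOM removal.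
5. No ring is constructed: both benzene rings are bought intact (ring A in 1, ring B in 4) and joined in step 7.

## Route

**Step 1**
Reactants: 1 olivetolic acid (2,4-dihydroxy-6-pentylbenzoic acid)
Product: 2 methyl 2-hydroxy-4-methoxy-6-pentylbenzoate
Conditions: MeI (2.2 equiv), K2CO3, acetone, reflux
Reagents that add atoms: iodomethane, CI
Why: SN2 O-methylation (Williamson) of the carboxylate and the free para-phenoxide, while the 2-OH hydrogen-bonded to the ester carbonyl is not alkylated at this stoichiometry.

**Step 2**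
Reactants: 2 methyl 2-hydroxy-4-methoxy-6-pentylbenzoate
Product: 3 2-hydroxy-4-methoxy-6-pentylbenzoic acid
Conditions: KOH, DMSO/H2O (4:1), 90 °C; then cold 2 M HCl
Reagents that add atoms: potassium hydroxide, [K+].[OH-]
Why: Saponification (acyl–oxygen cleavage) of the hindered ester by poorly solvated hydroxide in aqueous DMSO; the aryl methyl ether is inert and cold acidification avoids decarboxylation.

**Step 3**
Reactants: 4 5-propylresorcinol (5-propylbenzene-1,3-diol)
Product: 6 2,4-dihydroxy-6-propylbenzaldehyde, via iminium chloride 5 (not isolated)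
Conditions: POCl3, DMF, 0 °C → rt; then H2O, 50 °C
Reagents that add atoms: N,N-dimethylformamide, CN(C)C=O; water, O
Why: Vilsmeier–Haack formylation; the bulky chloroiminium electrophile attacks the position para to one OH and ortho to the other (not the crowded site between the two OH groups), and water hydrolyses iminium 5 to the aldehyde.

**Step 4**
Reactants: 6 2,4-dihydroxy-6-propylbenzaldehyde
Product: 7 2-hydroxy-4-(methoxymethoxy)-6-propylbenzaldehyde
Conditions: MOMCl (1.05 equiv), K2CO3, acetone, 0 °C → rt
Reagents that add atoms: chloromethyl methyl ether, COCCl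
Why: Selective Williamson-type O-alkylation of the more acidic, unchelated 4-OH; the 2-OH is tied up in a hydrogen bond to the formyl group.

**Step 5**
Reactants: 7 2-hydroxy-4-(methoxymethoxy)-6-propylbenzaldehyde
Product: 8 2-methoxy-4-(methoxymethoxy)-6-propylbenzaldehyde
Conditions: MeI, K2CO3, DMF, rt
Reagents that add atoms: iodomethane, CI
Why: Williamson O-methylation of the remaining chelated phenol, which is deprotonated in DMF; the MOM acetal and the aldehyde are stable to base.

**Step 6**
Reactants: 8 2-methoxy-4-(methoxymethoxy)-6-propylbenzaldehyde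
Product: 9 4-hydroxy-2-methoxy-6-propylbenzaldehyde
Conditions: 3 M aq. HCl, THF, 50 °C
Reagents that add atoms: none
Why: Acid-catalysed acetal hydrolysis removes the MOM group through an oxocarbenium ion, leaving the aryl methyl ether and the aldehyde untouched.

**Step 7**
Reactants: 3 2-hydroxy-4-methoxy-6-pentylbenzoic acid; 9 4-hydroxy-2-methoxy-6-propylbenzaldehyde
Product: 11 4-formyl-3-methoxy-5-propylphenyl 2-hydroxy-4-methoxy-6-pentylbenzoate, via mixed trifluoroacetic anhydride 10 (not isolated)
Conditions: TFAA, toluene, rt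
Reagents that add atoms: none
Why: Mixed-anhydride esterification; TFAA turns the electron-rich hindered acid into the acylium-like anhydride 10, which acylates the only unchelated phenol (that of 9), while the hydrogen-bonded 2-OH of ring A does not compete.

**Step 8**
Reactants: 11 4-formyl-3-methoxy-5-propylphenyl 2-hydroxy-4-methoxy-6-pentylbenzoate
Product: 12 4-[(2-hydroxy-4-methoxy-6-pentylbenzoyl)oxy]-2-methoxy-6-propylbenzoic acid (target)
Conditions: NaClO2, NaH2PO4, 2-methyl-2-butene (excess), t-BuOH/THF/H2O, 0 °C → rt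
Reagents that add atoms: sodium chlorite, [Na+].[O-]Cl=O
Why: Pinnick oxidation of the aryl aldehyde by chlorous acid at about pH 4, where the depside ester is stable; 2-methyl-2-butene traps HOCl before it can chlorinate the phenolic ring A.

## Compound list

1 | olivetolic acid (2,4-dihydroxy-6-pentylbenzoic acid) | CCCCCc1cc(O)cc(O)c1C(=O)O | starting material
2 | methyl 2-hydroxy-4-methoxy-6-pentylbenzoate | CCCCCc1cc(OC)cc(O)c1C(=O)OC | intermediate
3 | 2-hydroxy-4-methoxy-6-pentylbenzoic acid | CCCCCc1cc(OC)cc(O)c1C(=O)O | intermediate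
4 | 5-propylresorcinol (5-propylbenzene-1,3-diol) | CCCc1cc(O)cc(O)c1 | starting material
5 | (2,4-dihydroxy-6-propylbenzylidene)dimethylammonium chloride (formed in the flask, step 3) | CCCc1cc(O)cc(O)c1C=[N+](C)C.[Cl-] | intermediate
6 | 2,4-dihydroxy-6-propylbenzaldehyde | CCCc1cc(O)cc(O)c1C=O | intermediate
7 | 2-hydroxy-4-(methoxymethoxy)-6-propylbenzaldehyde | CCCc1cc(OCOC)cc(O)c1C=O | intermediate
8 | 2-methoxy-4-(methoxymethoxy)-6-propylbenzaldehyde | CCCc1cc(OCOC)cc(OC)c1C=O | intermediate
9 | 4-hydroxy-2-methoxy-6-propylbenzaldehyde | CCCc1cc(O)cc(OC)c1C=O | intermediate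
10 | 2-hydroxy-4-methoxy-6-pentylbenzoic trifluoroacetic anhydride (formed in the flask, step 7) | CCCCCc1cc(OC)cc(O)c1C(=O)OC(=O)C(F)(F)F | intermediate
11 | 4-formyl-3-methoxy-5-propylphenyl 2-hydroxy-4-methoxy-6-pentylbenzoate | CCCCCc1cc(OC)cc(O)c1C(=O)Oc1cc(CCC)c(C=O)c(OC)c1 | intermediate
12 | 4-[(2-hydroxy-4-methoxy-6-pentylbenzoyl)oxy]-2-methoxy-6-propylbenzoic acid | CCCCCc1cc(OC)cc(O)c1C(=O)Oc1cc(CCC)c(C(=O)O)c(OC)c1 | target

## Step count

Total steps: 8 (steps 1–2 for ring A, steps 3–6 for ring B, steps 7–8 for coupling and oxidation).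
Longest linear sequence: 6 steps (4 → 6 → 7 → 8 → 9 → 11 → 12, steps 3–8).

## Steps most likely to fail, with fallbacks

**Step 7 (TFAA coupling).** The phenol of 9 is deactivated by the para-formyl group, and the hindered salicylic acid may self-condense. The fallback sets out from 3 and comes back at 11. Acid 3 is closed with acetone, TFAA and TFA at rt to the acyl ketal 7-methoxy-2,2-dimethyl-5-pentyl-4H-1,3-benzodioxin-4-one F1. The sodium phenoxide of 9 (NaH, THF/DMF, 0 → 60 °C) then opens F1 at the carbonyl with loss of acetone, giving 11 after mild acid work-up. The approach changes from electrophilic activation of a free acid to base-mediated ring-opening of a masked salicylate.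

**Step 8 (Pinnick oxidation on the depside).** The free-phenol ring A may be chlorinated, or the aryl ester cleaved. The fallback sets out from 8 and comes back at 12; the oxidation is moved ahead of the coupling and the acid is carried as a benzyl ester.
- Aldehyde 8, which has no free phenol, is oxidised with NaClO2/NaH2PO4/2-methyl-2-butene to 2-methoxy-4-(methoxymethoxy)-6-propylbenzoic acid F2.
- BnBr, K2CO3, DMF gives benzyl 2-methoxy-4-(methoxymethoxy)-6-propylbenzoate F3.
- 3 M aq. HCl/THF removes the MOM group to give benzyl 4-hydroxy-2-methoxy-6-propylbenzoate F4.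
- TFAA/toluene coupling of F4 with acid 3 (again through anhydride 10) gives benzyl 4-[(2-hydroxy-4-methoxy-6-pentylbenzoyl)oxy]-2-methoxy-6-propylbenzoate F5.
- Hydrogenolysis (H2, 10% Pd/C, EtOAc, rt) delivers 12.

**Step 2 (saponification of the doubly ortho-substituted ester).** Hydrolysis may be slow, and the acid may decarboxylate under forcing conditions. The fallback sets out from 1 and comes back at 3, replacing hydrolysis by hydrogenolysis. Acid 1 is esterified selectively at the carboxylate with BnBr, KHCO3, DMF, rt to benzyl 2,4-dihydroxy-6-pentylbenzoate F6. MeI (1.1 equiv), K2CO3, acetone methylates only the unchelated 4-OH to give benzyl 2-hydroxy-4-methoxy-6-pentylbenzoate F7. H2, 10% Pd/C, EtOAc at rt then releases 3 under neutral conditions.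

## Further compounds

F1 | step 7 | 7-methoxy-2,2-dimethyl-5-pentyl-4H-1,3-benzodioxin-4-one | CCCCCc1cc(OC)cc2OC(C)(C)OC(=O)c12
F2 | step 8 | 2-methoxy-4-(methoxymethoxy)-6-propylbenzoic acid | CCCc1cc(OCOC)cc(OC)c1C(=O)O
F3 | step 8 | benzyl 2-methoxy-4-(methoxymethoxy)-6-propylbenzoate | CCCc1cc(OCOC)cc(OC)c1C(=O)OCc1ccccc1
F4 | step 8 | benzyl 4-hydroxy-2-methoxy-6-propylbenzoate | CCCc1cc(O)cc(OC)c1C(=O)OCc1ccccc1
F5 | step 8 | benzyl 4-[(2-hydroxy-4-methoxy-6-pentylbenzoyl)oxy]-2-methoxy-6-propylbenzoate | CCCCCc1cc(OC)cc(O)c1C(=O)Oc1cc(CCC)c(C(=O)OCc2ccccc2)c(OC)c1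
F6 | step 2 | benzyl 2,4-dihydroxy-6-pentylbenzoate | CCCCCc1cc(O)cc(O)c1C(=O)OCc1ccccc1
F7 | step 2 | benzyl 2-hydroxy-4-methoxy-6-pentylbenzoate | CCCCCc1cc(OC)cc(O)c1C(=O)OCc1ccccc1
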